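(The data stem from a simulated flask for substances that don't exist, and the scatter is random.)

In these closed flasks I take the two substrates and the two products together to stay at 100 per cent of the charge, of which 50.0% is charged as left-handed substrate.

| setting | birch | cedar | red | teal |
|---|---|---|---|---|
| left-handed substrate | 0.45 M | 0.45 M | 0.45 M | 0.45 M |
| right-handed substrate | 0.45 M | 0.45 M | 0.45 M | 0.45 M |
| gas | 32 mM (held) | 32 mM (held) | 32 mM (held) | 32 mM (held) |
| precatalyst | 62 mM | 110 mM | 45 mM | 90 mM |
| remark | run made earlier | run made earlier |  |  |
| time |  |  | 10 d | 10 d |

| run | time / d | left-handed product / % |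
|---|---|---|
| birch | 0.250 | 1.0 |
| birch | 0.833 | 4.1 |
| birch | 1.25 | 5.8 |
| birch | 2.00 | 10.2 |
| birch | 3.00 | 15.6 |
| birch | 4.00 | 20.8 |
| birch | 5.00 | 25.8 |
| cedar | 0.417 | 1.6 |
| cedar | 0.625 | 3.2 |
| cedar | 0.833 | 3.9 |
| cedar | 1.25 | 6.5 |
| cedar | 2.00 | 9.9 |
| cedar | 3.00 | 15.3 |
| cedar | 5.00 | 25.2 |

(readings scatter by 0.3 percentage points)

- partner is single-handed; left-handed substrate and right-handed substrate are mirror images of each other, charged as a racemate, each of them at the stated concentration
- at the start none of the gas is in solution
- the handed part of partner does not stay in what it makes, so the products of the two hands are mirror images too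

- which of the two there is more of at the end, red (left-handed product / right-handed product)
- which of the two there is more of at the end, teal (left-handed product / right-handed product)
- final left-handed product, as a percentage of the left-handed substrate and right-handed substrate together charged, in red
- final left-handed product, as a percentage of the left-handed substrate and right-handed substrate together charged, in teal

At 5.00 d birch, with [precatalyst] 62 mM, reads 25.8% left-handed product, and cedar, with 110 mM, reads 25.2%: a gap of 0.6 percentage points against a scatter of 0.3 points per reading. Their mean over that time gives 0.0510 d⁻¹, which I call the delivery rate: the fraction of the whole charge arriving as left-handed product per day. Birch gains 0.0510 d⁻¹ up to 2.00 d and 0.0520 d⁻¹ after it, so its readings show no fall in slope while the product climbs to half of the left-handed charge; birch reads as zero order in substrate over this stretch.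

Carried to 10 d, the line gives 51.0%, and it meets the 50.0% of the left-handed charge at 9.80 d, just inside the time. Taking the left-handed charge as the ceiling of my estimate, I commit to about 50.0% left-handed product in red and in teal, with left-handed as the larger product; that choice is an inference, as birch and cedar report no right-handed product.

The weak link is red, whose [precatalyst] lies below both runs. Birch and cedar give an apparent order in precatalyst of −0.0410, and going from birch down to red moves the slope by a factor of 1.01, so I keep red on the line.

The forecast calls the rate “zero order in both substrate and precatalyst” and gives left-handed product as the larger product in red and left-handed product in teal, with 43% for red and 48% for teal; both lie below my figure.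

The larger product is left-handed product in red and left-handed product in teal, and left-handed product stands at 47.3% in red and 47.9% in teal.

    partner + left-handed substrate → left-handed product (k = 1.37 × 10⁻⁴ L mol⁻¹ s⁻¹)
    partner + right-handed substrate → right-handed product (k = 4.37 × 10⁻⁶ L mol⁻¹ s⁻¹)
    left-handed substrate + racemization catalyst ⇌ right-handed substrate + racemization catalyst, rate k3*[racemization catalyst]*[left-handed substrate] forward; the back reaction follows from the equilibrium constant (k = 1.80 × 10⁻⁴ L mol⁻¹ s⁻¹)
    gas ⇌ partner, rate k4*(csat - [partner]) (kL = 2.97 × 10⁻⁵ s⁻¹)
    partner + precatalyst → racemization catalyst + spent reagent (k = 4.70 × 10⁻⁵ L mol⁻¹ s⁻¹)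

At 10.0 d red holds 47.3% left-handed product and 20.8% left-handed substrate, together 68.1%, more than the 50.0% charged as that hand. For red read at 2.5 d, the delivery rate gives 12.7%, and that flask holds 13.2% left-handed product.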